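**Retrosynthetic overview** (locants: isoflavone unprimed, its ring B primed, flavone unit double-primed)
1. The target is a 5,7-dihydroxyisoflavone whose ring B is joined at C3' to C8'' of an apigenin unit; it is released last by sixfold O-demethylation of its hexamethyl ether.
2. Feature used: ring A of the isoflavone carries oxygen at C5 and C7, with C5–O next to C4a, so the ring C bonds O1–C8a and C4–C4a span the formal triple bond of 3,5-dimethoxybenzyne, and the methoxy group that becomes C5–OMe steers an oxygen nucleophile to the carbon that becomes C8a.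
3. Key disconnection: isoflavone ring C is cut into an o-silylaryl triflate (aryne precursor) and a flavone-bearing methyl 2-aryl-3-hydroxyacrylate, whose enol O goes to C8a and whose ester carbonyl becomes C4.
4. The hydroxyacrylate comes from Claisen formylation of a methyl arylacetate, itself made by Suzuki coupling (C3'–C8'') of 8-iodo-tri-O-methylapigenin with an arylacetate boronate; the silyl triflate comes from 3,5-dimethoxyphenol by carbamate-directed ortho-silylation.
5. Ring order: both flavone rings and all benzene rings are bought; isoflavone ring C is the only ring made, in step 8.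

Key step: step 8

Remark: the target is specified without axial chirality at the C3'–C8'' bond (three small ortho substituents), so no atroposelective step is planned. The formylacetate enol is drawn as its hydrogen-bonded Z form; the E enol and the aldehyde tautomer give the same enolate.

**Route**

Step 1
Reactants: 1 3,5-dimethoxyphenol
Product: 2 3,5-dimethoxyphenyl N-isopropylcarbamate
Conditions: i-PrNCO, Et3N (cat.), CH2Cl2, rt
Reagents that add atoms: isopropyl isocyanate, CC(C)N=C=O
Why: Base-catalysed addition of the phenol O–H to the isocyanate (carbamoylation) is clean for electron-rich phenols and installs a removable ortho-directing group.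

Step 2
Reactants: 2 3,5-dimethoxyphenyl N-isopropylcarbamate
Product: 5 3,5-dimethoxy-2-(trimethylsilyl)phenyl N-isopropylcarbamate, via N-silyl carbamate 3 (not isolated), via N,C-bis-silyl carbamate 4 (not isolated)
Conditions: TMSOTf, TMEDA, Et2O, 0 °C → rt; n-BuLi, TMEDA, −78 °C; TMSCl, −78 °C → rt; aq NaHSO4
Reagents that add atoms: trimethylsilyl trifluoromethanesulfonate, C[Si](C)(C)OS(=O)(=O)C(F)(F)F (its silyl group is carried only by 3 and 4); chlorotrimethylsilane, C[Si](C)(C)Cl
Why: Directed ortho-metalation: in situ N-silylation makes the carbamate a strong, non-acidic director, n-BuLi/TMEDA removes the C2 proton flanked by the carbamate and a methoxy group, TMSCl traps the aryllithium, and the N-silyl group is lost in the acidic work-up.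

Step 3
Reactants: 5 3,5-dimethoxy-2-(trimethylsilyl)phenyl N-isopropylcarbamate
Product: 7 3,5-dimethoxy-2-(trimethylsilyl)phenyl trifluoromethanesulfonate, via silylphenol 6 (not isolated)
Conditions: DBU, Et2NH, MeCN, 40 °C; then PhNTf2, rt
Reagents that add atoms: N-phenylbis(trifluoromethanesulfonimide), O=S(=O)(N(c1ccccc1)S(=O)(=O)C(F)(F)F)C(F)(F)F
Why: DBU induces E1cB cleavage of the N–H carbamate to the phenoxide and isopropyl isocyanate (scavenged by diethylamine as a urea), and the phenoxide is triflated in the same pot, conditions mild enough to keep the ortho C–Si bond.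

Step 4
Reactants: 8 4',5,7-trimethoxyflavone (tri-O-methylapigenin)
Product: 9 8-iodo-5,7-dimethoxy-2-(4-methoxyphenyl)-4H-chromen-4-one
Conditions: I2, CF3CO2Ag, CH2Cl2, rt, dark
Reagents that add atoms: iodine, [I][I]
Why: Electrophilic aromatic iodination by silver-activated iodine occurs on the electron-rich ring A, and in 5-O-alkylated 5,7-dioxygenated flavones the established site is C8 (ortho to the 7-methoxy group and ring oxygen, para to the 5-methoxy group) rather than C6, C3 or ring B.

Step 5
Reactants: 10 methyl 2-(3-bromo-4-methoxyphenyl)acetate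
Product: 11 methyl 2-[4-methoxy-3-(4,4,5,5-tetramethyl-1,3,2-dioxaborolan-2-yl)phenyl]acetate
Conditions: B2pin2, PdCl2(dppf) (cat.), KOAc, 1,4-dioxane, 90 °C
Reagents that add atoms: bis(pinacolato)diboron, CC1(C)OB(OC1(C)C)B1OC(C)(C)C(C)(C)O1
Why: Miyaura borylation of an aryl bromide with the weak base KOAc tolerates the methyl ester and its benzylic C–H bonds.

Step 6
Reactants: 9 8-iodo-5,7-dimethoxy-2-(4-methoxyphenyl)-4H-chromen-4-one; 11 methyl 2-[4-methoxy-3-(4,4,5,5-tetramethyl-1,3,2-dioxaborolan-2-yl)phenyl]acetate
Product: 12 methyl 2-{3-[5,7-dimethoxy-2-(4-methoxyphenyl)-4-oxo-4H-chromen-8-yl]-4-methoxyphenyl}acetate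
Conditions: Pd(OAc)2 (cat.), SPhos, K3PO4, toluene/H2O 10:1, 90 °C
Reagents that add atoms: none
Why: Suzuki–Miyaura coupling after oxidative addition of the C8–I bond to zerovalent palladium; the bulky electron-rich biarylphosphine suits a biaryl with three ortho substituents, and K3PO4 in mostly toluene keeps ester hydrolysis slow.

Step 7
Reactants: 12 methyl 2-{3-[5,7-dimethoxy-2-(4-methoxyphenyl)-4-oxo-4H-chromen-8-yl]-4-methoxyphenyl}acetate; 13 methyl formate
Product: 14 methyl (Z)-3-hydroxy-2-{3-[5,7-dimethoxy-2-(4-methoxyphenyl)-4-oxo-4H-chromen-8-yl]-4-methoxyphenyl}prop-2-enoate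
Conditions: NaH (3 equiv), 13 (excess), THF, 0 °C → rt; then 1 M HCl
Reagents that add atoms: none
Why: Crossed Claisen condensation (C-formylation) of the ester enolate with non-enolisable methyl formate is driven by formation of the stabilised sodium enolate of the product; the flavone has no acidic C–H, and acidification should give the hydrogen-bonded Z enol.

Step 8
Reactants: 14 methyl (Z)-3-hydroxy-2-{3-[5,7-dimethoxy-2-(4-methoxyphenyl)-4-oxo-4H-chromen-8-yl]-4-methoxyphenyl}prop-2-enoate; 7 3,5-dimethoxy-2-(trimethylsilyl)phenyl trifluoromethanesulfonate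
Product: 16 5,7-dimethoxy-3-{3-[5,7-dimethoxy-2-(4-methoxyphenyl)-4-oxo-4H-chromen-8-yl]-4-methoxyphenyl}-4H-chromen-4-one (hexa-O-methyl ether of the target), via 3,5-dimethoxybenzyne 15 (not isolated)
Conditions: 7 (2 equiv), CsF (5 equiv), THF, 65 °C
Reagents that add atoms: none
Why: Proposed new method: fluoride removes the silyl group of 7 and triflate leaves to give aryne 15 while fluoride also deprotonates the acidic enol 14; the enolate oxygen adds to the aryne carbon meta to the neighbouring methoxy group (future C8a), and the aryl anion left ortho to that methoxy group (future C4a) attacks the cis ester carbonyl and expels methoxide. The closest known reaction is the CsF-induced annulation of methyl salicylates with o-silylaryl triflates to xanthones, in which a phenoxide takes the part played here by the enolate oxygen of a formylacetate. Ring C closes by a 6-exo-trig acyl substitution (O1–C8a first, then C4–C4a), and no stereocentre is formed. Site selectivity on the aryne should follow the distortion and inductive effect of the adjacent methoxy group, the usual pattern for 3-alkoxybenzynes. The step also needs O- over C-arylation of the ambident enolate: the carbon terminus is fully substituted and flanked by aryl, ester and formyl groups, whereas the formyl-derived oxygen is unhindered and carries most of the charge, which should favour capture there by a very reactive aryne. THF is chosen over MeCN so that ring closure of the aryl anion can outrun its protonation.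

Step 9
Reactants: 16 hexa-O-methyl ether of the target
Product: 17 5,7-dihydroxy-3-{4-hydroxy-3-[5,7-dihydroxy-2-(4-hydroxyphenyl)-4-oxo-4H-chromen-8-yl]phenyl}-4H-chromen-4-one (target, CNP0142623.0)
Conditions: BBr3 (excess), CH2Cl2, −78 °C → rt; then MeOH/H2O
Reagents that add atoms: none
Why: BBr3-mediated cleavage of aryl methyl ethers (O-coordination, then bromide attack on methyl) should remove all six methyl groups, the two peri ethers being assisted by chelation to the C4 carbonyls, while the aprotic low-temperature conditions should leave both pyranone rings and the biaryl bond intact.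

**Compound list**
1 | 3,5-dimethoxyphenol | COc1cc(O)cc(OC)c1 | starting material
2 | 3,5-dimethoxyphenyl N-isopropylcarbamate | COc1cc(OC)cc(OC(=O)NC(C)C)c1 | intermediate
3 | 3,5-dimethoxyphenyl N-isopropyl-N-(trimethylsilyl)carbamate | COc1cc(OC)cc(OC(=O)N(C(C)C)[Si](C)(C)C)c1 | intermediate (not isolated)
4 | 3,5-dimethoxy-2-(trimethylsilyl)phenyl N-isopropyl-N-(trimethylsilyl)carbamate | COc1cc(OC)c([Si](C)(C)C)c(OC(=O)N(C(C)C)[Si](C)(C)C)c1 | intermediate (not isolated)
5 | 3,5-dimethoxy-2-(trimethylsilyl)phenyl N-isopropylcarbamate | COc1cc(OC)c([Si](C)(C)C)c(OC(=O)NC(C)C)c1 | intermediate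
6 | 3,5-dimethoxy-2-(trimethylsilyl)phenol | COc1cc(OC)c([Si](C)(C)C)c(O)c1 | intermediate (not isolated)
7 | 3,5-dimethoxy-2-(trimethylsilyl)phenyl trifluoromethanesulfonate | COc1cc(OC)c([Si](C)(C)C)c(OS(=O)(=O)C(F)(F)F)c1 | intermediate
8 | 4',5,7-trimethoxyflavone (tri-O-methylapigenin) | COc1ccc(-c2cc(=O)c3c(OC)cc(OC)cc3o2)cc1 | starting material
9 | 8-iodo-5,7-dimethoxy-2-(4-methoxyphenyl)-4H-chromen-4-one | COc1ccc(-c2cc(=O)c3c(OC)cc(OC)c(I)c3o2)cc1 | intermediate
10 | methyl 2-(3-bromo-4-methoxyphenyl)acetate | COC(=O)Cc1ccc(OC)c(Br)c1 | starting material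
11 | methyl 2-[4-methoxy-3-(4,4,5,5-tetramethyl-1,3,2-dioxaborolan-2-yl)phenyl]acetate | COC(=O)Cc1ccc(OC)c(B2OC(C)(C)C(C)(C)O2)c1 | intermediate
12 | methyl 2-{3-[5,7-dimethoxy-2-(4-methoxyphenyl)-4-oxo-4H-chromen-8-yl]-4-methoxyphenyl}acetate | COC(=O)Cc1ccc(OC)c(-c2c(OC)cc(OC)c3c(=O)cc(-c4ccc(OC)cc4)oc23)c1 | intermediate
13 | methyl formate | COC=O | starting material
14 | methyl (Z)-3-hydroxy-2-{3-[5,7-dimethoxy-2-(4-methoxyphenyl)-4-oxo-4H-chromen-8-yl]-4-methoxyphenyl}prop-2-enoate | COC(=O)/C(=C\O)c1ccc(OC)c(-c2c(OC)cc(OC)c3c(=O)cc(-c4ccc(OC)cc4)oc23)c1 | intermediate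
15 | 3,5-dimethoxybenzyne (1,2-didehydro-3,5-dimethoxybenzene) | COC1=CC(OC)=CC#C1 | intermediate (not isolated)
16 | 5,7-dimethoxy-3-{3-[5,7-dimethoxy-2-(4-methoxyphenyl)-4-oxo-4H-chromen-8-yl]-4-methoxyphenyl}-4H-chromen-4-one (hexa-O-methyl ether of the target) | O=c1c(-c2ccc(OC)c(-c3c(OC)cc(OC)c4c(=O)cc(-c5ccc(OC)cc5)oc34)c2)coc2cc(OC)cc(OC)c12 | intermediate
17 | 5,7-dihydroxy-3-{4-hydroxy-3-[5,7-dihydroxy-2-(4-hydroxyphenyl)-4-oxo-4H-chromen-8-yl]phenyl}-4H-chromen-4-one | O=c1c(-c2ccc(O)c(-c3c(O)cc(O)c4c(=O)cc(-c5ccc(O)cc5)oc34)c2)coc2cc(O)cc(O)c12 | target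

**Step count**
Total step count: 9.
Longest linear sequence: 5 steps (steps 1, 2, 3, 8, 9; equally steps 4 or 5, then 6, 7, 8, 9).

**Steps most likely to fail**

Step 8 (proposed new method). The ambident enolate may be captured at carbon instead of oxygen, after which the aryl anion adds to the formyl group and the aryne ends up inserted into the C–CHO bond. The aryl anion formed after O-arylation may also be protonated before it reaches the ester, leaving an open aryl vinyl ether, and liberated methoxide may consume aryne. The fallback uses the classical deoxybenzoin route; it sets out from 12 (with 1) and comes back at 16. Ester 12 would be saponified (LiOH, THF/H2O, rt, then acid) to 2-{3-[5,7-dimethoxy-2-(4-methoxyphenyl)-4-oxo-4H-chromen-8-yl]-4-methoxyphenyl}acetic acid F1. F1 and 3,5-dimethoxyphenol 1 would be heated in BF3·OEt2 at 80 °C, a Friedel–Crafts acylation that the boron chelate steers ortho to the free hydroxyl, to give the deoxybenzoin 1-(2-hydroxy-4,6-dimethoxyphenyl)-2-{3-[5,7-dimethoxy-2-(4-methoxyphenyl)-4-oxo-4H-chromen-8-yl]-4-methoxyphenyl}ethan-1-one F2. Heating F2 with N,N-dimethylformamide dimethyl acetal (toluene, 90 °C) would form the enaminone, which closes onto the phenol with loss of dimethylamine to give 16.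

Step 6. Transmetallation at the doubly ortho-flanked C8 centre may be slow, so that protodeboronation of the ortho-methoxy boronate and hydrolysis of the methyl ester by aqueous base outrun the coupling. The fallback is a base-free Stille coupling; it sets out from 10 (with 9) and comes back at 12. Bromide 10 would be stannylated (Me3SnSnMe3, Pd(PPh3)4, toluene, 100 °C) to methyl 2-[4-methoxy-3-(trimethylstannyl)phenyl]acetate F3. F3 would then be coupled with iodide 9 (Pd(PPh3)4, CuI, DMF, 80 °C) under neutral conditions to give 12.

Step 9. Ether cleavage may stop short of six, because partly demethylated boron complexes precipitate and the 7''-ether beside the biaryl axis is hindered. Forcing the reaction while HBr is present risks acid-triggered opening and reclosure of the 5-hydroxypyranone, a Wessely–Moser-type isomerisation that would move the aryl group from C8'' to C6''. The fallback stages the deprotection; it sets out from 16 and comes back at 17. BCl3 (CH2Cl2, 0 °C) would cleave only the two chelated peri ethers to give 5-hydroxy-3-{3-[5-hydroxy-7-methoxy-2-(4-methoxyphenyl)-4-oxo-4H-chromen-8-yl]-4-methoxyphenyl}-7-methoxy-4H-chromen-4-one F4. The four remaining ethers of F4 would then be cleaved by SN2 attack of NaSEt on methyl (DMF, 120 °C), conditions free of protic acid under which the peri phenoxides make both chromenones less prone to ring opening; acidification would give 17.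

**Further compounds**
F1 | step 8 | 2-{3-[5,7-dimethoxy-2-(4-methoxyphenyl)-4-oxo-4H-chromen-8-yl]-4-methoxyphenyl}acetic acid | OC(=O)Cc1ccc(OC)c(-c2c(OC)cc(OC)c3c(=O)cc(-c4ccc(OC)cc4)oc23)c1
F2 | step 8 | 1-(2-hydroxy-4,6-dimethoxyphenyl)-2-{3-[5,7-dimethoxy-2-(4-methoxyphenyl)-4-oxo-4H-chromen-8-yl]-4-methoxyphenyl}ethan-1-one | COc1cc(O)c(C(=O)Cc2ccc(OC)c(-c3c(OC)cc(OC)c4c(=O)cc(-c5ccc(OC)cc5)oc34)c2)c(OC)c1
F3 | step 6 | methyl 2-[4-methoxy-3-(trimethylstannyl)phenyl]acetate | COC(=O)Cc1ccc(OC)c([Sn](C)(C)C)c1
F4 | step 9 | 5-hydroxy-3-{3-[5-hydroxy-7-methoxy-2-(4-methoxyphenyl)-4-oxo-4H-chromen-8-yl]-4-methoxyphenyl}-7-methoxy-4H-chromen-4-one | O=c1c(-c2ccc(OC)c(-c3c(OC)cc(O)c4c(=O)cc(-c5ccc(OC)cc5)oc34)c2)coc2cc(OC)cc(O)c12
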